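**Retrosynthetic overview**

1. The acid is cut at the CH2–CH2 bond next to the dioxane (Julia–Kocienski olefination, then diimide). This gives an achiral (Z)-ylidene octalin allyl sulfone and a 1,2-dioxane aldehyde that carries all three stereocentres.
2. Enabling feature of the octalin: the ring-fusion double bond C4a=C8a belongs to both carbocycles, and in ring B it lies across from the C6–C7 bond, each flanked by one sp3 carbon (C5, quaternary, and C8). Both bonds are therefore olefin-metathesis retrons (C6–C7 at the alkene level). Cutting them opens ring A and ring B at once to an acyclic tetraene, in which the future ylidene is a spectator (Z)-enoate made by a stereoretentive Negishi coupling of a (Z)-enol triflate.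
3. Ring order: ring A (through C4a=C8a), then ring B (through C6=C7), in one double ring-closing metathesis; C6=C7 is hydrogenated in the next step. The 1,2-dioxane is built separately: tertiary C–O bond first (epoxide perhydrolysis, inversion), ring closure second (intramolecular SN2, inversion).
4. Stereocentres: the quaternary peroxy carbon comes from (R)-2-methylglycidol; the CH(CH3)–CH(O) pair comes from an anti-selective crotylboration.

Key step: step 7

Remark: locants of the bicyclic unit are naphthalene locants (ylidene carbon C2, gem-dimethyl carbon C5, ring-fusion carbons C4a and C8a); ring A carries the ylidene, ring B the gem-dimethyl group.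

**Route**

Step 1
Reactants: 1 trimethyl(3-methylbut-2-en-1-yl)silane; 2 methyl 4-chloro-4-oxobutanoate
Product: 3 methyl 5,5-dimethyl-4-oxohept-6-enoate
Conditions: AlCl3, CH2Cl2, −78 °C
Reagents that add atoms: none
Why: Lewis-acid-promoted acylation of an allylsilane (Hosomi–Sakurai-type SE2') delivers the acyl group to the γ-carbon of the prenyl unit, giving an α,α-dimethyl β,γ-unsaturated ketone that cannot conjugate because its α-carbon is quaternary.

Step 2
Reactants: 3 methyl 5,5-dimethyl-4-oxohept-6-enoate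
Product: 4 methyl 5,5-dimethyl-4-methylidenehept-6-enoate
Conditions: Zn, CH2Br2, TiCl4, THF, 0 °C to rt
Reagents that add atoms: dibromomethane, BrCBr
Why: Takai–Lombardo methylenation is non-basic, spares the ester and is the standard method for hindered, enolisable ketones.

Step 3
Reactants: 4 methyl 5,5-dimethyl-4-methylidenehept-6-enoate; 5 tert-butyl acetate
Product: 6 tert-butyl 7,7-dimethyl-6-methylidene-3-oxonon-8-enoate
Conditions: LiN(iPr)2 (2.2 equiv), 5 (2.2 equiv), THF, −78 °C; then 4, −78 to 0 °C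
Reagents that add atoms: none
Why: Crossed Claisen condensation of the methyl ester with the lithium enolate of tert-butyl acetate should give the β-keto ester, driven by deprotonation of the product.

Step 4
Reactants: 6 tert-butyl 7,7-dimethyl-6-methylidene-3-oxonon-8-enoate
Product: 7 tert-butyl (2Z)-7,7-dimethyl-6-methylidene-3-[(trifluoromethanesulfonyl)oxy]nona-2,8-dienoate
Conditions: (CF3SO2)2O, saturated aq. LiOH, toluene, 5 °C
Reagents that add atoms: trifluoromethanesulfonic anhydride, O=S(=O)(OS(=O)(=O)C(F)(F)F)C(F)(F)F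
Why: O-Sulfonylation of the lithium-chelated (Z)-enolate of a β-keto ester should give the (Z)-enol triflate, which fixes the later ylidene geometry (triflate cis to the ester).

Step 5
Reactants: 8 3-chloro-2-(chloromethyl)prop-1-ene; 9 vinylmagnesium bromide
Product: 10 2-(chloromethyl)penta-1,4-diene
Conditions: CuI (5 mol%), THF, −30 to 0 °C, 8 in threefold excess
Reagents that add atoms: none
Why: Copper-catalysed allylic substitution of the symmetrical bis-allylic dichloride by a vinyl Grignard reagent gives one product whether it runs SN2 or SN2'; the excess of 8 suppresses double substitution.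

Step 6
Reactants: 7 tert-butyl (2Z)-7,7-dimethyl-6-methylidene-3-[(trifluoromethanesulfonyl)oxy]nona-2,8-dienoate; 10 2-(chloromethyl)penta-1,4-diene
Product: 12 tert-butyl (2Z)-7,7-dimethyl-6-methylidene-3-(2-methylidenepent-4-en-1-yl)nona-2,8-dienoate, via allylzinc chloride 11 (not isolated)
Conditions: 10, Zn dust, LiCl, THF, rt; then 7, Pd(PPh3)4 (5 mol%), THF, 0 °C to rt
Reagents that add atoms: none
Why: Negishi coupling of an enol triflate proceeds with retention at the sp2 carbon, so the new CH2 branch ends up cis to the ester (Z); the 2-substituted allylzinc is symmetrical, so no regiochemical question arises.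

Step 7
Reactants: 12 tert-butyl (2Z)-7,7-dimethyl-6-methylidene-3-(2-methylidenepent-4-en-1-yl)nona-2,8-dienoate
Product: 14 tert-butyl (2Z)-2-(5,5-dimethyl-3,4,5,8-tetrahydronaphthalen-2(1H)-ylidene)acetate, via monocyclic triene 13 (not isolated)
Conditions: [RuCl2(1,3-di-o-tolylimidazolidin-2-ylidene)(=CH-C6H4-2-OiPr)] (o-tolyl variant of the second-generation Hoveyda–Grubbs catalyst, 5–10 mol%), 1,4-benzoquinone (10 mol%), toluene/C6F6, 0.005 M, 80 °C, argon sparge
Reagents that add atoms: none
Why: A ruthenium alkylidene formed on the unhindered methylidene (future C8a) should engage the methylidene next to the quaternary carbon (future C4a) through a ruthenacyclobutane, expel ethene and close ring A as a six-membered ring by ring-closing metathesis onto the tetrasubstituted C4a=C8a olefin; the vinyl group on C5 and the allyl group on C8a are then held cis on the new double bond, and a second ring-closing metathesis (six-membered, C6=C7, ethene lost) closes ring B. The closest known reaction types are tandem (double) ring-closing metathesis of tetraenes to fused bicycles and ring-closing metathesis to tetrasubstituted cyclohexenes with o-tolyl-substituted carbene ruthenium catalysts. No stereocentre is created; the only stereo-element, the Z enoate, is trisubstituted and electron-poor and should stay a spectator, because engaging it would require an ester-substituted ruthenium carbene, so the geometry set in step 6 is carried into the ring. Chemoselectivity rests on ring size: among the four reactive olefins the only five- to seven-membered closures are the two wanted ones (other pairings give three-, eight- or ten-membered rings), and intermolecular metathesis of the terminal olefins is reversible. Loss of ethene and the stability of the bicyclic 1,4-diene, which cannot aromatise because C5 is quaternary, should drive the cascade.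

Step 8
Reactants: 14 tert-butyl (2Z)-2-(5,5-dimethyl-3,4,5,8-tetrahydronaphthalen-2(1H)-ylidene)acetate
Product: 15 tert-butyl (2Z)-2-(5,5-dimethyl-3,4,5,6,7,8-hexahydronaphthalen-2(1H)-ylidene)acetate
Conditions: H2 (1 atm), RhCl(PPh3)3 (5 mol%), benzene, rt
Reagents that add atoms: none
Why: Homogeneous hydrogenation with RhCl(PPh3)3 should reduce the cis-disubstituted C6=C7 olefin and leave the tetrasubstituted olefin and the trisubstituted, ester-conjugated olefin untouched (steric discrimination).

Step 9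
Reactants: 15 tert-butyl (2Z)-2-(5,5-dimethyl-3,4,5,6,7,8-hexahydronaphthalen-2(1H)-ylidene)acetate
Product: 16 (2Z)-2-(5,5-dimethyl-3,4,5,6,7,8-hexahydronaphthalen-2(1H)-ylidene)ethan-1-ol
Conditions: iBu2AlH (3 equiv), CH2Cl2, −78 to 0 °C; aq. Rochelle salt
Reagents that add atoms: none
Why: 1,2-Reduction of the α,β-unsaturated ester with the aluminium hydride gives the allylic alcohol without touching the olefin geometry.

Step 10
Reactants: 16 (2Z)-2-(5,5-dimethyl-3,4,5,6,7,8-hexahydronaphthalen-2(1H)-ylidene)ethan-1-ol; 17 1-phenyl-1H-tetrazole-5-thiol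
Product: 18 5-{[(2Z)-2-(5,5-dimethyl-3,4,5,6,7,8-hexahydronaphthalen-2(1H)-ylidene)ethyl]sulfanyl}-1-phenyl-1H-tetrazole
Conditions: PPh3, diisopropyl azodicarboxylate, THF, 0 °C to rt
Reagents that add atoms: none
Why: Mitsunobu thioetherification of a primary allylic alcohol proceeds by direct SN2 displacement and keeps the position and geometry of the double bond.

Step 11
Reactants: 18 5-{[(2Z)-2-(5,5-dimethyl-3,4,5,6,7,8-hexahydronaphthalen-2(1H)-ylidene)ethyl]sulfanyl}-1-phenyl-1H-tetrazole
Product: 19 5-{[(2Z)-2-(5,5-dimethyl-3,4,5,6,7,8-hexahydronaphthalen-2(1H)-ylidene)ethyl]sulfonyl}-1-phenyl-1H-tetrazole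
Conditions: H2O2 (30% aq.), (NH4)6Mo7O24·4H2O (10 mol%), EtOH, 0 °C to rt
Reagents that add atoms: hydrogen peroxide, OO
Why: Molybdate-catalysed oxidation of the sulfide to the sulfone should outpace epoxidation of the olefins at low temperature (standard preparation of allylic Julia–Kocienski reagents).

Step 12
Reactants: 20 [(2R)-2-methyloxiran-2-yl]methanol; 21 allylmagnesium bromide
Product: 22 (2S)-2-methylhept-6-ene-1,2-diol
Conditions: CuI (10 mol%), THF, −30 to 0 °C, 21 (2.5 equiv)
Reagents that add atoms: none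
Why: Copper-catalysed Grignard opening of the epoxide at its CH2 terminus leaves the quaternary stereocentre untouched, so the configuration of the chiral-pool epoxide is carried over.

Step 13
Reactants: 22 (2S)-2-methylhept-6-ene-1,2-diol
Product: 24 (2S)-2-(but-3-en-1-yl)-2-methyloxirane, via primary monotosylate 23 (not isolated)
Conditions: TsCl, Et3N, Bu2SnO (2 mol%), CH2Cl2, 0 °C; then K2CO3, MeOH, rt
Reagents that add atoms: none
Why: Selective sulfonylation of the primary hydroxyl and Williamson closure by the tertiary alkoxide rebuild a 2,2-disubstituted epoxide with the C–O bond of the stereocentre intact.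

Step 14
Reactants: 24 (2S)-2-(but-3-en-1-yl)-2-methyloxirane
Product: 26 3-[(2S)-2-methyloxiran-2-yl]propanal, via ozonide 25 (not isolated)
Conditions: O3, CH2Cl2, −78 °C; then Me2S, −78 °C to rt
Reagents that add atoms: ozone, [O-][O+]=O
Why: Ozonolysis with reductive work-up cleaves the only olefin; the epoxide is inert.

Step 15
Reactants: 26 3-[(2S)-2-methyloxiran-2-yl]propanal
Product: 27 (3R,4S)-3-methyl-6-[(2S)-2-methyloxiran-2-yl]hex-1-en-4-ol
Conditions: (S,S)-tartrate (E)-crotylboronate, 4 Å molecular sieves, toluene, −78 °C; then aq. NaHCO3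
Reagents that add atoms: diisopropyl (4S,5S)-2-[(2E)-but-2-en-1-yl]-1,3,2-dioxaborolane-4,5-dicarboxylate, C/C=C/CB1O[C@H](C(=O)OC(C)C)[C@H](O1)C(=O)OC(C)C
Why: Roush (E)-crotylboration through a chair Zimmerman–Traxler transition state gives the anti homoallylic alcohol, and the (S,S)-tartrate directs addition to the Re face, setting both new stereocentres; the minor facial isomer is a diastereomer and should be removable later.

Step 16
Reactants: 27 (3R,4S)-3-methyl-6-[(2S)-2-methyloxiran-2-yl]hex-1-en-4-ol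
Product: 28 (3R,4S)-3-methyl-6-[(2S)-2-methyloxiran-2-yl]hex-1-en-4-yl methanesulfonate
Conditions: MsCl, Et3N, CH2Cl2, −20 °C
Reagents that add atoms: methanesulfonyl chloride, CS(=O)(=O)Cl
Why: Sulfonylation under basic conditions activates the secondary carbon for displacement and removes the free hydroxyl that could otherwise open the epoxide to a tetrahydrofuran.

Step 17
Reactants: 28 (3R,4S)-3-methyl-6-[(2S)-2-methyloxiran-2-yl]hex-1-en-4-yl methanesulfonate
Product: 29 (3R,4S,7R)-7-hydroperoxy-8-hydroxy-3,7-dimethyloct-1-en-4-yl methanesulfonate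
Conditions: anhydrous H2O2 in Et2O, H3PMo12O40 (5 mol%), rt
Reagents that add atoms: hydrogen peroxide, OO
Why: Phosphomolybdic-acid-catalysed perhydrolysis of a 2,2-disubstituted epoxide occurs at the tertiary carbon by anti (SN2-like) attack, so the tertiary hydroperoxide should form with inversion and set the quaternary peroxy stereocentre.

Step 18
Reactants: 29 (3R,4S,7R)-7-hydroperoxy-8-hydroxy-3,7-dimethyloct-1-en-4-yl methanesulfonate
Product: 30 [(3R,6R)-6-[(2R)-but-3-en-2-yl]-3-methyl-1,2-dioxan-3-yl]methanol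
Conditions: KOtBu (1.05 equiv), 18-crown-6, THF, −20 to 0 °C
Reagents that add atoms: none
Why: Intramolecular Williamson-type alkylation of the hydroperoxide anion (6-exo-tet) displaces the secondary mesylate with inversion, closing the 1,2-dioxane and setting the ring CH stereocentre.

Step 19
Reactants: 30 [(3R,6R)-6-[(2R)-but-3-en-2-yl]-3-methyl-1,2-dioxan-3-yl]methanol
Product: 33 (2S)-2-[(3R,6R)-6-(hydroxymethyl)-6-methyl-1,2-dioxan-3-yl]propanoic acid, via ozonide 31 (not isolated), via aldehyde 32 (not isolated)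
Conditions: O3, CH2Cl2, −78 °C; Me2S; then NaClO2, NaH2PO4, 2-methylbut-2-ene, t-BuOH/H2O, 0 °C
Reagents that add atoms: ozone, [O-][O+]=O; sodium chlorite, [Na+].[O-]Cl=O
Why: Ozonolysis of the vinyl group followed by Pinnick oxidation of the aldehyde gives the acid; dialkyl peroxides tolerate both, and the buffered, non-basic medium should preserve the α-stereocentre.

Step 20
Reactants: 33 (2S)-2-[(3R,6R)-6-(hydroxymethyl)-6-methyl-1,2-dioxan-3-yl]propanoic acid
Product: 34 methyl (2S)-2-[(3R,6R)-6-(hydroxymethyl)-6-methyl-1,2-dioxan-3-yl]propanoate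
Conditions: Me3SiCHN2, MeOH/toluene, 0 °C
Reagents that add atoms: (trimethylsilyl)diazomethane, C[Si](C)(C)C=[N+]=[N-]
Why: Esterification with the diazoalkane is neutral and selective for the carboxylic acid over the primary alcohol.

Step 21
Reactants: 34 methyl (2S)-2-[(3R,6R)-6-(hydroxymethyl)-6-methyl-1,2-dioxan-3-yl]propanoate
Product: 35 methyl (2S)-2-[(3R,6R)-6-formyl-6-methyl-1,2-dioxan-3-yl]propanoate
Conditions: Dess–Martin periodinane, NaHCO3, CH2Cl2, 0 °C to rt
Reagents that add atoms: none
Why: Dess–Martin oxidation of the primary alcohol gives an aldehyde that cannot enolise (quaternary α-carbon), and the peroxide is inert to the hypervalent iodine reagent.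

Step 22
Reactants: 19 5-{[(2Z)-2-(5,5-dimethyl-3,4,5,6,7,8-hexahydronaphthalen-2(1H)-ylidene)ethyl]sulfonyl}-1-phenyl-1H-tetrazole; 35 methyl (2S)-2-[(3R,6R)-6-formyl-6-methyl-1,2-dioxan-3-yl]propanoate
Product: 36 methyl (2S)-2-[(3R,6R)-6-[(1E,3Z)-3-(5,5-dimethyl-3,4,5,6,7,8-hexahydronaphthalen-2(1H)-ylidene)prop-1-en-1-yl]-6-methyl-1,2-dioxan-3-yl]propanoate (new disubstituted olefin expected mainly E; its geometry is irrelevant)
Conditions: KN(SiMe3)2 (1.1 equiv) added to 19 and 35, THF, −78 to −40 °C
Reagents that add atoms: none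
Why: Julia–Kocienski olefination (addition of the α-sulfonyl allyl anion, Smiles rearrangement, loss of SO2 and tetrazolone) joins the fragments; attack through the α-carbon keeps the Z trisubstituted olefin, and in-situ generation of the anion at low temperature limits its contact with the peroxide.

Step 23
Reactants: 36 methyl (2S)-2-[(3R,6R)-6-[(1E,3Z)-3-(5,5-dimethyl-3,4,5,6,7,8-hexahydronaphthalen-2(1H)-ylidene)prop-1-en-1-yl]-6-methyl-1,2-dioxan-3-yl]propanoate
Product: 37 methyl (2S)-2-[(3R,6S)-6-[(3Z)-3-(5,5-dimethyl-3,4,5,6,7,8-hexahydronaphthalen-2(1H)-ylidene)propyl]-6-methyl-1,2-dioxan-3-yl]propanoate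
Conditions: KO2CN=NCO2K, AcOH, MeOH/CH2Cl2, 0 °C to rt, added in portions and stopped after one equivalent of H2 is taken up
Reagents that add atoms: none
Why: Diimide transfers H2 concertedly to the less substituted end of the conjugated diene much faster than to tri- and tetrasubstituted olefins and does not cleave O–O bonds, so the saturated two-carbon link should result.

Step 24
Reactants: 37 methyl (2S)-2-[(3R,6S)-6-[(3Z)-3-(5,5-dimethyl-3,4,5,6,7,8-hexahydronaphthalen-2(1H)-ylidene)propyl]-6-methyl-1,2-dioxan-3-yl]propanoate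
Product: 38 (2S)-2-[(3R,6S)-6-[(3Z)-3-(5,5-dimethyl-3,4,5,6,7,8-hexahydronaphthalen-2(1H)-ylidene)propyl]-6-methyl-1,2-dioxan-3-yl]propanoic acid (CNP0223199.1)
Conditions: LiOH, THF/H2O, 0 °C to rt; then 1 M HCl to pH 4
Reagents that add atoms: lithium hydroxide, [Li+].[OH-]
Why: Mild saponification of the methyl ester is the usual last step for 1,2-dioxane propanoic acids and should leave the peroxide and the α-stereocentre intact.

**Compound list**

1 | trimethyl(3-methylbut-2-en-1-yl)silane | CC(C)=CC[Si](C)(C)C | starting material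
2 | methyl 4-chloro-4-oxobutanoate | COC(=O)CCC(Cl)=O | starting material
3 | methyl 5,5-dimethyl-4-oxohept-6-enoate | COC(=O)CCC(=O)C(C)(C)C=C | intermediate
4 | methyl 5,5-dimethyl-4-methylidenehept-6-enoate | COC(=O)CCC(=C)C(C)(C)C=C | intermediate
5 | tert-butyl acetate | CC(=O)OC(C)(C)C | starting material
6 | tert-butyl 7,7-dimethyl-6-methylidene-3-oxonon-8-enoate | CC(C)(C)OC(=O)CC(=O)CCC(=C)C(C)(C)C=C | intermediate
7 | tert-butyl (2Z)-7,7-dimethyl-6-methylidene-3-[(trifluoromethanesulfonyl)oxy]nona-2,8-dienoate | CC(C)(C)OC(=O)/C=C(\OS(=O)(=O)C(F)(F)F)/CCC(=C)C(C)(C)C=C | intermediate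
8 | 3-chloro-2-(chloromethyl)prop-1-ene | C=C(CCl)CCl | starting material
9 | vinylmagnesium bromide | C=C[Mg]Br | starting material
10 | 2-(chloromethyl)penta-1,4-diene | C=CCC(=C)CCl | intermediate
11 | chloro(2-methylidenepent-4-en-1-yl)zinc | C=CCC(=C)C[Zn]Cl | intermediate (not isolated)
12 | tert-butyl (2Z)-7,7-dimethyl-6-methylidene-3-(2-methylidenepent-4-en-1-yl)nona-2,8-dienoate | CC(C)(C)OC(=O)/C=C(\CC(=C)CC=C)/CCC(=C)C(C)(C)C=C | intermediate
13 | tert-butyl (2Z)-2-[4-(2-methylbut-3-en-2-yl)-3-(prop-2-en-1-yl)cyclohex-3-en-1-ylidene]acetate | CC(C)(C)OC(=O)/C=C1/CCC(C(C)(C)C=C)=C(CC=C)C1 | intermediate (not isolated)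
14 | tert-butyl (2Z)-2-(5,5-dimethyl-3,4,5,8-tetrahydronaphthalen-2(1H)-ylidene)acetate | CC(C)(C)OC(=O)/C=C1/CCC2=C(C1)CC=CC2(C)C | intermediate
15 | tert-butyl (2Z)-2-(5,5-dimethyl-3,4,5,6,7,8-hexahydronaphthalen-2(1H)-ylidene)acetate | CC(C)(C)OC(=O)/C=C1/CCC2=C(C1)CCCC2(C)C | intermediate
16 | (2Z)-2-(5,5-dimethyl-3,4,5,6,7,8-hexahydronaphthalen-2(1H)-ylidene)ethan-1-ol | OC/C=C1/CCC2=C(C1)CCCC2(C)C | intermediate
17 | 1-phenyl-1H-tetrazole-5-thiol | Sc1nnnn1-c1ccccc1 | starting material
18 | 5-{[(2Z)-2-(5,5-dimethyl-3,4,5,6,7,8-hexahydronaphthalen-2(1H)-ylidene)ethyl]sulfanyl}-1-phenyl-1H-tetrazole | c1ccccc1-n1nnnc1SC/C=C1/CCC2=C(C1)CCCC2(C)C | intermediate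
19 | 5-{[(2Z)-2-(5,5-dimethyl-3,4,5,6,7,8-hexahydronaphthalen-2(1H)-ylidene)ethyl]sulfonyl}-1-phenyl-1H-tetrazole | c1ccccc1-n1nnnc1S(=O)(=O)C/C=C1/CCC2=C(C1)CCCC2(C)C | intermediate
20 | [(2R)-2-methyloxiran-2-yl]methanol | C[C@@]1(CO)CO1 | starting material
21 | allylmagnesium bromide | C=CC[Mg]Br | starting material
22 | (2S)-2-methylhept-6-ene-1,2-diol | C=CCC[C@@](O)(C)CO | intermediate
23 | (2S)-2-hydroxy-2-methylhept-6-en-1-yl 4-methylbenzenesulfonate | C=CCC[C@@](O)(C)COS(=O)(=O)c1ccc(C)cc1 | intermediate (not isolated)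
24 | (2S)-2-(but-3-en-1-yl)-2-methyloxirane | C=CCC[C@@]1(C)CO1 | intermediate
25 | 3-{2-[(2S)-2-methyloxiran-2-yl]ethyl}-1,2,4-trioxolane | C1(CC[C@@]2(C)CO2)OCOO1 | intermediate (not isolated)
26 | 3-[(2S)-2-methyloxiran-2-yl]propanal | O=CCC[C@@]1(C)CO1 | intermediate
27 | (3R,4S)-3-methyl-6-[(2S)-2-methyloxiran-2-yl]hex-1-en-4-ol | C[C@H](C=C)[C@@H](O)CC[C@@]1(C)CO1 | intermediate
28 | (3R,4S)-3-methyl-6-[(2S)-2-methyloxiran-2-yl]hex-1-en-4-yl methanesulfonate | C[C@H](C=C)[C@@H](OS(C)(=O)=O)CC[C@@]1(C)CO1 | intermediate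
29 | (3R,4S,7R)-7-hydroperoxy-8-hydroxy-3,7-dimethyloct-1-en-4-yl methanesulfonate | C[C@H](C=C)[C@@H](OS(C)(=O)=O)CC[C@](C)(CO)OO | intermediate
30 | [(3R,6R)-6-[(2R)-but-3-en-2-yl]-3-methyl-1,2-dioxan-3-yl]methanol | C[C@H](C=C)[C@H]1CC[C@](C)(CO)OO1 | intermediate
31 | {(3R,6R)-3-methyl-6-[(1S)-1-(1,2,4-trioxolan-3-yl)ethyl]-1,2-dioxan-3-yl}methanol (trioxolane carbon unassigned) | C[C@H](C1OCOO1)[C@H]1CC[C@](C)(CO)OO1 | intermediate (not isolated)
32 | (2S)-2-[(3R,6R)-6-(hydroxymethyl)-6-methyl-1,2-dioxan-3-yl]propanal | C[C@H](C=O)[C@H]1CC[C@](C)(CO)OO1 | intermediate (not isolated)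
33 | (2S)-2-[(3R,6R)-6-(hydroxymethyl)-6-methyl-1,2-dioxan-3-yl]propanoic acid | C[C@H](C(=O)O)[C@H]1CC[C@](C)(CO)OO1 | intermediate
34 | methyl (2S)-2-[(3R,6R)-6-(hydroxymethyl)-6-methyl-1,2-dioxan-3-yl]propanoate | C[C@H](C(=O)OC)[C@H]1CC[C@](C)(CO)OO1 | intermediate
35 | methyl (2S)-2-[(3R,6R)-6-formyl-6-methyl-1,2-dioxan-3-yl]propanoate | C[C@H](C(=O)OC)[C@H]1CC[C@](C)(C=O)OO1 | intermediate
36 | methyl (2S)-2-[(3R,6R)-6-[(1E,3Z)-3-(5,5-dimethyl-3,4,5,6,7,8-hexahydronaphthalen-2(1H)-ylidene)prop-1-en-1-yl]-6-methyl-1,2-dioxan-3-yl]propanoate | C[C@H](C(=O)OC)[C@H]1CC[C@](C)(/C=C/C=C2/CCC3=C(CCCC3(C)C)C2)OO1 | intermediate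
37 | methyl (2S)-2-[(3R,6S)-6-[(3Z)-3-(5,5-dimethyl-3,4,5,6,7,8-hexahydronaphthalen-2(1H)-ylidene)propyl]-6-methyl-1,2-dioxan-3-yl]propanoate | C[C@H](C(=O)OC)[C@H]1CC[C@](C)(CC/C=C2/CCC3=C(CCCC3(C)C)C2)OO1 | intermediate
38 | (2S)-2-[(3R,6S)-6-[(3Z)-3-(5,5-dimethyl-3,4,5,6,7,8-hexahydronaphthalen-2(1H)-ylidene)propyl]-6-methyl-1,2-dioxan-3-yl]propanoic acid | C[C@H](C(=O)O)[C@H]1CC[C@](C)(CC/C=C2/CCC3=C(CCCC3(C)C)C2)OO1 | target

**Step count and risks**

Total step count: 24. Longest linear sequence: 13 steps (steps 1–4, 6–11 and 22–24; the dioxane branch, steps 12–21 and 22–24, is equally long).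

Steps most likely to fail:

1. Step 7. The ruthenium alkylidene may fail to close the hindered tetrasubstituted olefin next to the quaternary carbon, so that the substrate is diverted into reversible oligomerisation through its terminal olefins while the catalyst decomposes. Fallback (aromatic route without metathesis, setting out from 2 and returning at 15): Friedel–Crafts acylation of anisole with 2 (AlCl3, CH2Cl2) should give methyl 4-(4-methoxyphenyl)-4-oxobutanoate F1. Geminal dimethylation of the aryl ketone with Me2TiCl2 (CH2Cl2, −30 °C) gives methyl 4-(4-methoxyphenyl)-4-methylpentanoate F2, and saponification gives 4-(4-methoxyphenyl)-4-methylpentanoic acid F3. Cyclisation in polyphosphoric acid gives 7-methoxy-4,4-dimethyl-3,4-dihydronaphthalen-1(2H)-one F4, and hydrogenolysis of the benzylic ketone (H2, Pd/C, AcOH) gives 6-methoxy-1,1-dimethyl-1,2,3,4-tetrahydronaphthalene F5. Birch reduction (Li, NH3, t-BuOH) gives 6-methoxy-1,1-dimethyl-1,2,3,4,5,8-hexahydronaphthalene F6, and mild hydrolysis with oxalic acid gives 5,5-dimethyl-3,4,5,6,7,8-hexahydronaphthalen-2(1H)-one F7. Horner–Wadsworth–Emmons olefination with tert-butyl (diethoxyphosphoryl)acetate (LiCl, DBU, MeCN) then gives 15 together with tert-butyl (2E)-2-(5,5-dimethyl-3,4,5,6,7,8-hexahydronaphthalen-2(1H)-ylidene)acetate F8, to be separated on AgNO3-impregnated silica. This fallback gives up control of the ylidene geometry and relies on that separation.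

2. Step 17. Ionisation of the activated epoxide to a tertiary cation would erode the configuration of the quaternary carbon, and the β-hydroxy hydroperoxide may fragment or the mesylate eliminate under the base of step 18. Fallback (secondary peroxide first, ring closure by acid; sets out from 27 and returns at 30): 27 is converted with (CF3SO2)2O and 2,6-lutidine (CH2Cl2, −78 °C) into (3R,4S)-3-methyl-6-[(2S)-2-methyloxiran-2-yl]hex-1-en-4-yl trifluoromethanesulfonate F9. Displacement with the potassium salt of 2-methoxypropan-2-yl hydroperoxide (KOtBu, THF, −78 to −20 °C) should give, with inversion, (2S)-2-{(3R,4R)-4-[(2-methoxypropan-2-yl)peroxy]-3-methylhex-5-en-1-yl}-2-methyloxirane F10. Aqueous acetic acid in THF removes the ketal to give (2S)-2-[(3R,4R)-4-hydroperoxy-3-methylhex-5-en-1-yl]-2-methyloxirane F11. Under the same acid F11 should open the epoxide intramolecularly at the tertiary carbon (6-exo, anti, inversion) to give 30.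

3. Step 22. The sulfonyl carbanion or the amide base may attack the O–O bond or deprotonate next to the ester (β-elimination opening the dioxane), and addition to the hindered aldehyde may be slow; the following mono-reduction of the diene also depends on clean material from this step. Fallback (neutral union by cross-metathesis, setting out from 35 and 16 and returning at 36): Wittig methylenation of 35 (Ph3P=CH2, THF, −78 °C) gives methyl (2S)-2-[(3R,6R)-6-ethenyl-6-methyl-1,2-dioxan-3-yl]propanoate F12. Oxidation of 16 with MnO2 gives (2Z)-2-(5,5-dimethyl-3,4,5,6,7,8-hexahydronaphthalen-2(1H)-ylidene)acetaldehyde F13, and methylenation gives (2Z)-5,5-dimethyl-2-(prop-2-en-1-ylidene)-1,2,3,4,5,6,7,8-octahydronaphthalene F14. Cross-metathesis of F12 with F14 (second-generation Hoveyda–Grubbs catalyst, CH2Cl2, 40 °C), a reaction type that tolerates dialkyl peroxides, should give 36.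

**Further compounds**

F1 | step 7 | methyl 4-(4-methoxyphenyl)-4-oxobutanoate | COC(=O)CCC(=O)c1ccc(OC)cc1
F2 | step 7 | methyl 4-(4-methoxyphenyl)-4-methylpentanoate | COC(=O)CCC(C)(C)c1ccc(OC)cc1
F3 | step 7 | 4-(4-methoxyphenyl)-4-methylpentanoic acid | OC(=O)CCC(C)(C)c1ccc(OC)cc1
F4 | step 7 | 7-methoxy-4,4-dimethyl-3,4-dihydronaphthalen-1(2H)-one | COc1ccc2c(c1)C(=O)CCC2(C)C
F5 | step 7 | 6-methoxy-1,1-dimethyl-1,2,3,4-tetrahydronaphthalene | COc1ccc2c(c1)CCCC2(C)C
F6 | step 7 | 6-methoxy-1,1-dimethyl-1,2,3,4,5,8-hexahydronaphthalene | COC1=CCC2=C(C1)CCCC2(C)C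
F7 | step 7 | 5,5-dimethyl-3,4,5,6,7,8-hexahydronaphthalen-2(1H)-one | O=C1CCC2=C(C1)CCCC2(C)C
F8 | step 7 | tert-butyl (2E)-2-(5,5-dimethyl-3,4,5,6,7,8-hexahydronaphthalen-2(1H)-ylidene)acetate | CC(C)(C)OC(=O)/C=C1\CCC2=C(C1)CCCC2(C)C
F9 | step 17 | (3R,4S)-3-methyl-6-[(2S)-2-methyloxiran-2-yl]hex-1-en-4-yl trifluoromethanesulfonate | C[C@H](C=C)[C@@H](OS(=O)(=O)C(F)(F)F)CC[C@@]1(C)CO1
F10 | step 17 | (2S)-2-{(3R,4R)-4-[(2-methoxypropan-2-yl)peroxy]-3-methylhex-5-en-1-yl}-2-methyloxirane | C[C@H](C=C)[C@H](OOC(C)(C)OC)CC[C@@]1(C)CO1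
F11 | step 17 | (2S)-2-[(3R,4R)-4-hydroperoxy-3-methylhex-5-en-1-yl]-2-methyloxirane | C[C@H](C=C)[C@H](OO)CC[C@@]1(C)CO1
F12 | step 22 | methyl (2S)-2-[(3R,6R)-6-ethenyl-6-methyl-1,2-dioxan-3-yl]propanoate | C[C@H](C(=O)OC)[C@H]1CC[C@](C)(C=C)OO1
F13 | step 22 | (2Z)-2-(5,5-dimethyl-3,4,5,6,7,8-hexahydronaphthalen-2(1H)-ylidene)acetaldehyde | O=C/C=C1/CCC2=C(C1)CCCC2(C)C
F14 | step 22 | (2Z)-5,5-dimethyl-2-(prop-2-en-1-ylidene)-1,2,3,4,5,6,7,8-octahydronaphthalene | C=C/C=C1/CCC2=C(C1)CCCC2(C)C
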